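**Retrosynthetic overview**

1. The target has ring A (cyclohexene, C1 and C10–C14) trans-fused to the ten-membered ring C1–C10, which carries the γ-lactone (C7, C8, C17, C19). The plan rests on C2: an allylic carbinol wedged between the quaternary C1 and the Z C3=C4 alkene, whose aldehyde has no α-hydrogen.
2. Last C–C bond: C2–C3, by chromium/nickel-mediated addition of the Z alkenyl iodide to the C2 aldehyde, which closes the ten-membered ring; then C2 acetylation.
3. Seco aldehyde: Z iodo diene from a C3–C4 silylalkyne; γ-lactone by SmI2 Reformatsky closure (C17 to C8) of a C7 2-bromopropanoate onto a C8 ketone.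
4. C9–C10: chromium allylation of a C6–C9 aldehyde (from L-threitol acetonide; C5=C6 by bromo-Wittig, then Sonogashira) with a ring A allylic bromide (from (S)-carvone; C1 by double alkylation, C14 acetate by Criegee rearrangement).
5. Ring order: ring A (from carvone), then the lactone, then the ten-membered ring.

Key step: step 24

Remark: briarane numbering (C1–C20) is used for all intermediates; α is the face of ring A that carries the C14 oxygen, β the face that carries the C15 methyl.
Remark: the α-bromo ylide of step 8 is taken as the preformed, isolable reagent (from Ph3P=CHCO2Et, Br2 and Et3N).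
Remark: 2-bromopropanoyl bromide is used racemic; the bromine-bearing carbon is lost as a stereocenter in step 19.

**Route**

Step 1
Reactants: 1 (S)-(+)-carvone
Product: 3 6-[(triisopropylsilyloxy)methyl]carvone (trans isomer drawn), via lithium dienolate 2 (not isolated)
Conditions: LiN(iPr)2, THF, −78 °C; then (iPr)3SiOCH2Cl, −78 to −20 °C
Reagents that add atoms: (triisopropylsiloxy)methyl chloride, ClCO[Si](C(C)C)(C(C)C)C(C)C
Why: Kinetic α′-deprotonation of the enone and C-alkylation of the lithium enolate with a reactive chloromethyl ether (enolate alkoxymethylation) places the future C2 carbon on C1; the new stereocenter is erased in step 2, so its configuration does not matter.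

Step 2
Reactants: 3 6-[(triisopropylsilyloxy)methyl]carvone
Product: 5 6-methyl-6-[(triisopropylsilyloxy)methyl]carvone (methyl trans to isopropenyl), via lithium enolate 4 (not isolated)
Conditions: LiN(iPr)2, THF, −78 °C; then MeI, DMPU, −78 to −30 °C
Reagents that add atoms: iodomethane, CI
Why: Enolate alkylation in which MeI approaches the trisubstituted enolate on the face opposite to the neighbouring isopropenyl group, which sets the quaternary C1 with the methyl β and the silyloxymethyl arm α (cis to the C14 substituent).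

Step 3
Reactants: 5 6-methyl-6-[(triisopropylsilyloxy)methyl]carvone
Product: 7 ring A acetoxy enone (C10 ketone; C11=C12; C14 α-OAc), via methoxy hydroperoxide 6 (not isolated)
Conditions: O3, CH2Cl2/MeOH, −78 °C; then Ac2O, Et3N, DMAP (cat.), 0 °C to rt
Reagents that add atoms: ozone, [O-][O+]=O; methanol, CO
Why: Ozone cleaves the electron-rich isopropenyl group in preference to the enone, and Criegee rearrangement of the derived peracetate moves C14 from carbon to oxygen with retention, so the carvone stereocenter becomes the C14 acetate.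

Step 4
Reactants: 7 ring A acetoxy enone
Product: 8 ring A allylic alcohol (C10 carbinol, α-OH drawn)
Conditions: NaBH4, CeCl3·7H2O, MeOH, −40 to 0 °C
Reagents that add atoms: none
Why: Luche 1,2-reduction of the enone leaves the acetate and the silyl ether untouched; the configuration of the C10 carbinol is lost again in step 14 and need not be controlled.

Step 5
Reactants: 8 ring A allylic alcohol
Product: 9 ring A allylic bromide (C12–Br, C10=C11; C12 epimers)
Conditions: PBr3, pyridine (cat.), Et2O, −20 to 0 °C; used crude
Reagents that add atoms: phosphorus tribromide, BrP(Br)Br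
Why: Bromination of the hindered neopentyl allylic alcohol is expected to go with allylic transposition (SN2′) to the less hindered C12 bromide; any regio- or stereoisomer gives the same allylchromium reagent in step 14.

Step 6
Reactants: 10 2,3-O-isopropylidene-L-threitol
Product: 11 mono-PMB ether of 10
Conditions: NaH (1.0 equiv), 4-methoxybenzyl chloride, Bu4NI (cat.), THF/DMF, 0 °C to rt
Reagents that add atoms: 4-methoxybenzyl chloride, COc1ccc(CCl)cc1
Why: Williamson monoalkylation of the twofold-symmetric diol through its monoalkoxide; the two hydroxyls are equivalent, so no regiochemical question arises.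

Step 7
Reactants: 11 mono-PMB ether
Product: 12 C6 aldehyde (4-O-PMB-2,3-O-isopropylidene-L-threose)
Conditions: Dess–Martin periodinane, pyridine, CH2Cl2, 0 °C to rt
Reagents that add atoms: none
Why: Dess–Martin oxidation gives the α-alkoxy aldehyde under near-neutral conditions that should not epimerise C7.

Step 8
Reactants: 12 C6 aldehyde
Product: 13 ethyl (Z)-2-bromo enoate (C5–Br cis to C7, ester trans)
Conditions: Ph3P=C(Br)CO2Et, CH2Cl2, 0 °C to rt
Reagents that add atoms: ethyl 2-bromo-2-(triphenyl-λ5-phosphanylidene)acetate, CCOC(=O)C(Br)=P(c1ccccc1)(c1ccccc1)c1ccccc1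
Why: Wittig olefination with the stabilised α-bromo ylide places the ester trans to C7, which fixes the C5=C6 geometry with the future C16 trans and the bromine (future C4) cis to C7.

Step 9
Reactants: 13 ethyl (Z)-2-bromo enoate; 14 trimethylsilylacetylene
Product: 15 ethyl (E)-enynoate (C3–C4 silylalkyne on C5)
Conditions: PdCl2(PPh3)2 (cat.), CuI (cat.), iPr2NH, THF, rt
Reagents that add atoms: none
Why: Sonogashira coupling of the activated alkenyl bromide proceeds with retention of alkene geometry and installs C3–C4 as a silyl-capped alkyne.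

Step 10
Reactants: 15 ethyl (E)-enynoate
Product: 16 C16 allylic alcohol
Conditions: iBu2AlH (2.5 equiv), CH2Cl2, −78 °C
Reagents that add atoms: none
Why: 1,2-Reduction of the conjugated ester with iBu2AlH gives the allylic alcohol without touching the silylalkyne, the acetonide or the PMB ether.

Step 11
Reactants: 16 C16 allylic alcohol
Product: 17 C16 acetate
Conditions: Ac2O, pyridine, DMAP (cat.), CH2Cl2, 0 °C
Reagents that add atoms: acetic anhydride, CC(=O)OC(C)=O
Why: Acylation of the primary allylic alcohol installs the C16 acetate of the target, which later steps are chosen to tolerate.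

Step 12
Reactants: 17 C16 acetate
Product: 18 C9 alcohol
Conditions: DDQ, CH2Cl2/pH 7 buffer, 0 °C
Reagents that add atoms: none
Why: Oxidative cleavage of the PMB ether (benzylic hydride abstraction, then hydrolysis) frees the primary C9 hydroxyl and leaves the acetate, acetonide and enyne intact.

Step 13
Reactants: 18 C9 alcohol
Product: 19 C9 aldehyde (C7,C8 trans-acetonide)
Conditions: Dess–Martin periodinane, pyridine, CH2Cl2, 0 °C to rt; used directly
Reagents that add atoms: none
Why: Dess–Martin oxidation gives the α-alkoxy aldehyde needed for the fragment union.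

Step 14
Reactants: 9 ring A allylic bromide; 19 C9 aldehyde
Product: 20 coupled homoallylic alcohol (C9–C10 bond; 9S, 10S; C11=C12)
Conditions: CrCl2 (4 equiv), THF, 0 °C to rt
Reagents that add atoms: none
Why: Nozaki–Hiyama allylation in which the allylchromium from 9 carries the metal on the less hindered C12 and adds through C10 in a closed chair transition state on the β face (anti to the axial C1 silyloxymethyl arm, and an α-axial metal at C12 would clash with an axial C14 acetate), which sets 10S and, through the ring-bound Z allyl geometry, the syn-related 9S carbinol, a sense reinforced by Felkin–Anh addition to the threo α-alkoxy aldehyde.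

Step 15
Reactants: 20 coupled homoallylic alcohol
Product: 21 C9 acetate
Conditions: Ac2O, pyridine, DMAP (cat.), CH2Cl2, rt
Reagents that add atoms: acetic anhydride, CC(=O)OC(C)=O
Why: Acylation of the only free hydroxyl installs the C9 acetate of the target before the neighbouring diol is unmasked.

Step 16
Reactants: 21 C9 acetate
Product: 22 C7,C8-diol
Conditions: AcOH/H2O (4:1), 45 °C
Reagents that add atoms: none
Why: Acid-catalysed acetal hydrolysis removes the acetonide under conditions mild enough for the acetates, the silyl ether and the silylalkyne.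

Step 17
Reactants: 22 C7,C8-diol; 23 2-bromopropanoyl bromide
Product: 24 C7 2-bromopropanoate (C8–OH free)
Conditions: 2,4,6-collidine, CH2Cl2, −78 °C
Reagents that add atoms: none
Why: Regioselective O-acylation of the diol should go to the allylic C7 hydroxyl, which is far less hindered than the C8 hydroxyl wedged between the C9 acetate and ring A; the bromine-bearing carbon is an epimer mixture that converges in step 19.

Step 18
Reactants: 24 C7 2-bromopropanoate
Product: 25 C8 ketone
Conditions: Dess–Martin periodinane, pyridine, CH2Cl2, 0 °C; used directly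
Reagents that add atoms: none
Why: Dess–Martin oxidation of the remaining secondary alcohol is near-neutral, chosen so that the acidic allylic C7–H next to the new ketone is not epimerised.

Step 19
Reactants: 25 C8 ketone
Product: 26 γ-lactone (8S tertiary alcohol, 17R methyl; silylalkyne)
Conditions: SmI2 (2.2 equiv, slow addition), THF, −78 °C; then aq. NH4Cl
Reagents that add atoms: none
Why: SmI2-mediated intramolecular Reformatsky reaction in which reduction of the C–Br bond gives a trivalent samarium enolate that adds to the C8 ketone through a chelated transition state; the C9 branch takes the position trans to the C6 substituent on C7 (hydroxyl cis to C6, 8S) and the C17 methyl ends cis to the hydroxyl and trans to the C9 branch (17R), which is also the more stable arrangement.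

Step 20
Reactants: 26 γ-lactone
Product: 27 iodoalkyne
Conditions: N-iodosuccinimide, AgNO3 (cat.), DMF, rt, dark
Reagents that add atoms: N-iodosuccinimide, O=C1CCC(=O)N1I
Why: Silver-catalysed iododesilylation converts the alkynylsilane directly into the 1-iodoalkyne without base, so the acetates and the lactone are not at risk.

Step 21
Reactants: 27 iodoalkyne
Product: 28 Z alkenyl iodide (C2 silyl ether)
Conditions: 2-nitrobenzenesulfonylhydrazide, Et3N, THF/i-PrOH, rt
Reagents that add atoms: none
Why: Diimide generated in the flask adds two hydrogens syn to the 1-iodoalkyne (diimide semi-reduction), which gives the Z C3=C4 alkenyl iodide, while the trisubstituted alkenes should react much more slowly.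

Step 22
Reactants: 28 Z alkenyl iodide
Product: 29 C2 alcohol
Conditions: HF·pyridine, pyridine, THF, 0 °C to rt
Reagents that add atoms: none
Why: Fluoride cleavage of the primary triisopropylsilyl ether under buffered acidic conditions spares the acetates, the lactone and the alkenyl iodide and avoids base-induced acyl migration.

Step 23
Reactants: 29 C2 alcohol
Product: 30 seco C2 aldehyde with Z C3 alkenyl iodide
Conditions: Dess–Martin periodinane, pyridine, CH2Cl2, 0 °C to rt
Reagents that add atoms: none
Why: Dess–Martin oxidation of the neopentyl primary alcohol gives the aldehyde on the quaternary C1, which cannot enolise.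

Step 24
Reactants: 30 seco C2 aldehyde with Z C3 alkenyl iodide
Product: 31 2-deacetyl target (free C2 alcohol)
Conditions: CrCl2 (10 equiv), NiCl2 (cat.), degassed DMSO, rt, 2 mM, slow addition of 30
Reagents that add atoms: none
Why: Zerovalent nickel, formed from NiCl2 by CrCl2, inserts into the C3–I bond with retention of the Z geometry and passes the alkenyl group to trivalent chromium, and this alkenylchromium adds to the C2 aldehyde. The closest known reaction type is the Nozaki–Hiyama–Kishi macrocyclization of alkenyl iodide aldehydes to medium and large carbocycles. The ten-membered ring closes by a 10-exo-trig attack of C3 on the carbonyl carbon C2, and the Z C3=C4 bond, the preformed E C5=C6 bond and the trans arrangement of the two arms on ring A hold C3 close to C2. The new stereocenter C2 is set by the substrate: the chromium-bound carbonyl oxygen should stay on the outside of the forming ring, turned away from the C14 acetate, so that C3 adds to the Si face and gives the 2S alcohol. The step needs the alkenyl iodide and the aldehyde to react beside a lactone, three acetates and a free tertiary hydroxyl, which alkenylchromium reagents tolerate, and it needs ring closure to outrun intermolecular coupling, which high dilution and slow addition secure. The aldehyde on the quaternary C1 has no α-hydrogen, so it cannot enolise or epimerise under the Lewis-acidic conditions.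

Step 25
Reactants: 31 2-deacetyl target
Product: 32 CNP0224753.2
Conditions: Ac2O, pyridine, DMAP (cat.), CH2Cl2, 0 °C to rt
Reagents that add atoms: acetic anhydride, CC(=O)OC(C)=O
Why: Chemoselective acylation of the secondary allylic C2 alcohol should leave the hindered tertiary C8 hydroxyl untouched.

**Compound list**

1 | (S)-(+)-carvone | CC1=CC[C@@H](CC1=O)C(C)=C | starting material
2 | lithium dienolate of 1 (O-lithio, enolate toward the future C1) | [Li]OC1=C[C@@H](C(C)=C)CC=C1C | intermediate
3 | 6-[(triisopropylsilyloxy)methyl]carvone, CH2OSi(iPr)3 trans to isopropenyl | O=C1C(C)=CC[C@H](C(C)=C)[C@H]1CO[Si](C(C)C)(C(C)C)C(C)C | intermediate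
4 | lithium enolate of 3 | [Li]OC1=C(CO[Si](C(C)C)(C(C)C)C(C)C)[C@@H](C(C)=C)CC=C1C | intermediate
5 | 6-methyl-6-[(triisopropylsilyloxy)methyl]carvone, methyl trans to isopropenyl (quaternary C1) | O=C1C(C)=CC[C@H](C(C)=C)[C@]1(C)CO[Si](C(C)C)(C(C)C)C(C)C | intermediate
6 | methoxy hydroperoxide from ozonolysis of 5 (C14 bears C(CH3)(OCH3)OOH) | O=C1C(C)=CC[C@H](C(C)(OC)OO)[C@]1(C)CO[Si](C(C)C)(C(C)C)C(C)C | intermediate
7 | ring A acetoxy enone: C10 ketone, C11=C12, C14 α-acetate, C1 β-methyl and α-CH2OSi(iPr)3 | O=C1C(C)=CC[C@H](OC(C)=O)[C@]1(C)CO[Si](C(C)C)(C(C)C)C(C)C | intermediate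
8 | ring A allylic alcohol: C10 carbinol (α-OH drawn), C11=C12 | O[C@@H]1C(C)=CC[C@H](OC(C)=O)[C@]1(C)CO[Si](C(C)C)(C(C)C)C(C)C | intermediate
9 | ring A allylic bromide: C12–Br (both epimers), C10=C11 | C1=C(C)C(Br)C[C@H](OC(C)=O)[C@]1(C)CO[Si](C(C)C)(C(C)C)C(C)C | intermediate
10 | 2,3-O-isopropylidene-L-threitol, (4S,5S)-2,2-dimethyl-1,3-dioxolane-4,5-dimethanol | OC[C@@H]1OC(C)(C)O[C@H]1CO | starting material
11 | mono-(4-methoxybenzyl) ether of 10 (PMB on the future C9 oxygen) | COc1ccc(COC[C@@H]2OC(C)(C)O[C@H]2CO)cc1 | intermediate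
12 | 4-O-PMB-2,3-O-isopropylidene-L-threose (C6 aldehyde) | COc1ccc(COC[C@@H]2OC(C)(C)O[C@H]2C=O)cc1 | intermediate
13 | ethyl (Z)-2-bromo enoate: C6=C5(Br)CO2Et, bromine cis to C7 | COc1ccc(COC[C@@H]2OC(C)(C)O[C@H]2/C=C(\Br)C(=O)OCC)cc1 | intermediate
14 | trimethylsilylacetylene | C[Si](C)(C)C#C | starting material
15 | ethyl (E)-enynoate: C5 carries C≡C–SiMe3 (cis to C7) and CO2Et (trans to C7) | COc1ccc(COC[C@@H]2OC(C)(C)O[C@H]2/C=C(\C#C[Si](C)(C)C)C(=O)OCC)cc1 | intermediate
16 | C16 allylic alcohol | COc1ccc(COC[C@@H]2OC(C)(C)O[C@H]2/C=C(\C#C[Si](C)(C)C)CO)cc1 | intermediate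
17 | C16 acetate | COc1ccc(COC[C@@H]2OC(C)(C)O[C@H]2/C=C(\C#C[Si](C)(C)C)COC(C)=O)cc1 | intermediate
18 | C9 alcohol (C7,C8 acetonide; C16 acetate; silylenyne) | OC[C@@H]1OC(C)(C)O[C@H]1/C=C(\C#C[Si](C)(C)C)COC(C)=O | intermediate
19 | C9 aldehyde (C7,C8 trans-acetonide; C16 acetate; silylenyne) | O=C[C@@H]1OC(C)(C)O[C@H]1/C=C(\C#C[Si](C)(C)C)COC(C)=O | intermediate
20 | coupled homoallylic alcohol: C9–C10 bond, 9S-OH, 10S, C11=C12, C7,C8 acetonide | CC(=O)OC/C(=C/[C@@H]1OC(C)(C)O[C@H]1[C@@H](O)[C@H]1C(C)=CC[C@H](OC(C)=O)[C@]1(C)CO[Si](C(C)C)(C(C)C)C(C)C)C#C[Si](C)(C)C | intermediate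
21 | C9 acetate of 20 | CC(=O)OC/C(=C/[C@@H]1OC(C)(C)O[C@H]1[C@@H](OC(C)=O)[C@H]1C(C)=CC[C@H](OC(C)=O)[C@]1(C)CO[Si](C(C)C)(C(C)C)C(C)C)C#C[Si](C)(C)C | intermediate
22 | C7,C8-diol | CC(=O)OC/C(=C/[C@H](O)[C@@H](O)[C@@H](OC(C)=O)[C@H]1C(C)=CC[C@H](OC(C)=O)[C@]1(C)CO[Si](C(C)C)(C(C)C)C(C)C)C#C[Si](C)(C)C | intermediate
23 | 2-bromopropanoyl bromide (racemic) | CC(Br)C(Br)=O | starting material
24 | C7 2-bromopropanoate, C8–OH free (epimers at the CHBr carbon) | CC(=O)OC/C(=C/[C@H](OC(=O)C(C)Br)[C@@H](O)[C@@H](OC(C)=O)[C@H]1C(C)=CC[C@H](OC(C)=O)[C@]1(C)CO[Si](C(C)C)(C(C)C)C(C)C)C#C[Si](C)(C)C | intermediate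
25 | C8 ketone with C7 2-bromopropanoate | CC(=O)OC/C(=C/[C@H](OC(=O)C(C)Br)C(=O)[C@@H](OC(C)=O)[C@H]1C(C)=CC[C@H](OC(C)=O)[C@]1(C)CO[Si](C(C)C)(C(C)C)C(C)C)C#C[Si](C)(C)C | intermediate
26 | γ-lactone (7S, 8S-OH, 17R-methyl) with C3–C4 silylalkyne and C2 silyl ether | CC(=O)OC/C(=C/[C@@H]1OC(=O)[C@H](C)[C@@]1(O)[C@@H](OC(C)=O)[C@H]1C(C)=CC[C@H](OC(C)=O)[C@]1(C)CO[Si](C(C)C)(C(C)C)C(C)C)C#C[Si](C)(C)C | intermediate
27 | iodoalkyne (C3–I) | CC(=O)OC/C(=C/[C@@H]1OC(=O)[C@H](C)[C@@]1(O)[C@@H](OC(C)=O)[C@H]1C(C)=CC[C@H](OC(C)=O)[C@]1(C)CO[Si](C(C)C)(C(C)C)C(C)C)C#CI | intermediate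
28 | Z alkenyl iodide with C2 triisopropylsilyl ether | CC(=O)OC/C(=C/[C@@H]1OC(=O)[C@H](C)[C@@]1(O)[C@@H](OC(C)=O)[C@H]1C(C)=CC[C@H](OC(C)=O)[C@]1(C)CO[Si](C(C)C)(C(C)C)C(C)C)/C=C\I | intermediate
29 | C2 primary alcohol | CC(=O)OC/C(=C/[C@@H]1OC(=O)[C@H](C)[C@@]1(O)[C@@H](OC(C)=O)[C@H]1C(C)=CC[C@H](OC(C)=O)[C@]1(C)CO)/C=C\I | intermediate
30 | seco C2 aldehyde with Z C3 alkenyl iodide (key-step precursor) | CC(=O)OC/C(=C/[C@@H]1OC(=O)[C@H](C)[C@@]1(O)[C@@H](OC(C)=O)[C@H]1C(C)=CC[C@H](OC(C)=O)[C@]1(C)C=O)/C=C\I | intermediate
31 | 2-deacetyl target (2S alcohol; key-step product) | CC(=O)OCC1=C/[C@@H]2OC(=O)[C@H](C)[C@@]2(O)[C@@H](OC(C)=O)[C@H]2C(C)=CC[C@H](OC(C)=O)[C@]2(C)[C@@H](O)/C=C\1 | intermediate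
32 | CNP0224753.2 (1R,2S,7S,8S,9S,10S,14S,17R; 3Z,5E) | CC(=O)OCC1=C/[C@@H]2OC(=O)[C@H](C)[C@@]2(O)[C@@H](OC(C)=O)[C@H]2C(C)=CC[C@H](OC(C)=O)[C@]2(C)[C@@H](OC(C)=O)/C=C\1 | target

**Counts**

Total steps: 25. Longest linear sequence: 20 steps (from 10 through steps 6–13 and 14–25); the carvone branch is 17 steps.

**Steps most likely to fail**

Step 24. The alkenylchromium may add to the wrong face of the C2 aldehyde, because the facial preference rests only on the conformation of the closing ring. Setting out from 30, the closure would then deliver mainly the C2 epimer of 31, F1. Dess–Martin oxidation of the allylic alcohol would give the macrocyclic C2 dienone F2, and its reduction (NaBH4 with CeCl3·7H2O, or an oxazaborolidine-catalysed borane reduction if the ring does not bias the hydride) would set C2 by hydride delivery in place of C–C bond formation and return to 31.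

Step 14. The allylchromium may attack from the α face of ring A or through C12, so that C10 and C9 diastereomers or the regioisomeric adduct form. Setting out from enone 7, copper-catalysed conjugate borylation (CuCl, NaOtBu, B2pin2, MeOH, THF) should place boron on C12 trans to the C14 acetate and give the β-boryl ketone F3. KN(SiMe3)2 with PhNTf2 would give the enol triflate F4, and reduction with Pd(OAc)2, PPh3, Bu3N and HCO2H the configurationally defined allylboronate F5. Allylboration of aldehyde 19 with F5 (neat, or with BF3·OEt2) passes through a closed chair transition state on the boron-bearing β face, so that C10 and C9 follow from the C12 stereocenter, and returns to 20.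

Step 19. Single-electron reduction may cleave the α-acyloxy and α-acetoxy groups of the ketone, or the samarium enolate may take the acidic C7 proton in place of closing the ring. Setting out from diol 22, acylation of the C7 hydroxyl with acryloyl chloride and collidine would give the acrylate F6, and Dess–Martin oxidation the keto acrylate F7. Conjugate reduction of F7 with [(Ph3P)CuH]6 generates the ester enolate regiospecifically, which closes onto the C8 ketone (reductive aldol cyclization) with the methyl cis to the hydroxyl and returns to lactone 26 without a single-electron reductant.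

**Further compounds**

F1 | step 24 | C2 epimer of 31 (2R alcohol) | CC(=O)OCC1=C/[C@@H]2OC(=O)[C@H](C)[C@@]2(O)[C@@H](OC(C)=O)[C@H]2C(C)=CC[C@H](OC(C)=O)[C@]2(C)[C@H](O)/C=C\1
F2 | step 24 | macrocyclic C2 ketone (cross-conjugated dienone) | CC(=O)OCC1=C/[C@@H]2OC(=O)[C@H](C)[C@@]2(O)[C@@H](OC(C)=O)[C@H]2C(C)=CC[C@H](OC(C)=O)[C@]2(C)C(=O)/C=C\1
F3 | step 14 | ring A β-boryl ketone (C12 β-Bpin, C10 ketone, C11 epimers) | O=C1C(C)[C@@H](B2OC(C)(C)C(C)(C)O2)C[C@H](OC(C)=O)[C@]1(C)CO[Si](C(C)C)(C(C)C)C(C)C
F4 | step 14 | ring A enol triflate (C10–OTf, C10=C11, C12 β-Bpin) | FC(F)(F)S(=O)(=O)OC1=C(C)[C@@H](B2OC(C)(C)C(C)(C)O2)C[C@H](OC(C)=O)[C@]1(C)CO[Si](C(C)C)(C(C)C)C(C)C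
F5 | step 14 | ring A allylboronate (C12 β-Bpin, C10=C11) | C1=C(C)[C@@H](B2OC(C)(C)C(C)(C)O2)C[C@H](OC(C)=O)[C@]1(C)CO[Si](C(C)C)(C(C)C)C(C)C
F6 | step 19 | C7 acrylate of diol 22 (C8–OH free) | CC(=O)OC/C(=C/[C@H](OC(=O)C=C)[C@@H](O)[C@@H](OC(C)=O)[C@H]1C(C)=CC[C@H](OC(C)=O)[C@]1(C)CO[Si](C(C)C)(C(C)C)C(C)C)C#C[Si](C)(C)C
F7 | step 19 | C8 ketone with C7 acrylate | CC(=O)OC/C(=C/[C@H](OC(=O)C=C)C(=O)[C@@H](OC(C)=O)[C@H]1C(C)=CC[C@H](OC(C)=O)[C@]1(C)CO[Si](C(C)C)(C(C)C)C(C)C)C#C[Si](C)(C)C
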